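**Retrosynthetic overview**
- The only strategic disconnection is the interflavonoid biaryl bond C5'(ring B)–C8(flavone); all other bonds are bought.
- This bond is made by a [3,3]-sigmatropic rearrangement of an aryloxysulfonium ion: sulfur placed at C6' of ring B is tethered to O7 of the flavone, so the carbon ortho to S (C5') joins the carbon ortho to O7 (C8). Sulfur is then excised.
- The single stereocentre, C2 (S), is bought in (2S)-homoeriodictyol 1, whose 3'-OMe steers sulfur para to itself, to C6'. The flavone half is bought as acacetin 2, whose 4'-OMe masks the ring F phenol.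
- No ring is constructed: rings A, C, B arrive intact in 1 and rings D, E, F in 2. Order of events: acetylate, put sulfur in, oxidise, couple/rearrange, take sulfur out, deprotect.

Assumption: the biaryl axis, which the target SMILES leaves undefined, is taken as not configurationally fixed (as in amentoflavone), and commercial (2S)-homoeriodictyol is taken as enantiopure (ee checked by chiral HPLC before use).

Notation: unprimed and primed locants (2–8, 2'–6') refer to the flavanone half (rings A, C, B); positions of the flavone half are written "flavone C8" and so on (rings D, E, F).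

**Step 1**
Reactants: 1 (2S)-homoeriodictyol
Product: 3 (2S)-homoeriodictyol 4',5,7-triacetate
Conditions: Ac2O, pyridine, 0 °C → rt
Reagents that add atoms: acetic anhydride, CC(=O)OC(C)=O
Why: Exhaustive O-acetylation caps the three phenols under conditions too weakly basic to open ring C (C2 stays S), and it leaves ring A an electron-poor diacetoxy aryl ketone while ring B keeps one strong donor, the 3'-OMe.

**Step 2**
Reactants: 3 (2S)-homoeriodictyol 4',5,7-triacetate
Product: 5 (2S)-6'-(methylsulfanyl)homoeriodictyol 4',5,7-triacetate, via 6'-dimethylsulfonium triflate 4 (not isolated)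
Conditions: DMSO, Tf2O, CH2Cl2, −78 °C; then 3, −78 → 0 °C; then Et3N, rt
Reagents that add atoms: dimethyl sulfoxide, CS(C)=O
Why: Electrophilic aromatic substitution by Tf2O-activated DMSO (interrupted Pummerer reaction) goes para to the only strong donor on ring B, the 3'-methoxy group, that is to C6' (the site at which acetylvanillin is brominated), and Et3N then removes one S-methyl group by SN2, C2 not being involved.

**Step 3**
Reactants: 5 (2S)-6'-(methylsulfanyl)homoeriodictyol 4',5,7-triacetate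
Product: 6 (2S)-6'-(methylsulfinyl)homoeriodictyol 4',5,7-triacetate (both epimers at sulfur)
Conditions: 30% aq. H2O2 (1.1 equiv), (CF3)2CHOH, rt
Reagents that add atoms: hydrogen peroxide, OO
Why: Hydrogen peroxide in hexafluoroisopropanol oxidises a sulfide to the sulfoxide and stops there, leaving ketone and aryl acetates alone; the new sulfur stereocentre is uncontrolled and irrelevant because sulfur is removed later.

**Step 4**
Reactants: 6 (2S)-6'-(methylsulfinyl)homoeriodictyol 4',5,7-triacetate; 2 acacetin (1.5 equiv)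
Product: 9 (2S)-5'-(acacetin-8-yl)-6'-(methylsulfanyl)homoeriodictyol 4',5,7-triacetate, via trifluoroacetoxysulfonium salt 7 (not isolated), via 7-aryloxysulfonium salt 8 (not isolated)
Conditions: TFAA (1.5 equiv), CH2Cl2–MeCN, −40 °C → rt; then aq. NaHCO3
Reagents that add atoms: none
Why: TFAA activates the sulfoxide, the 7-OH of 2 (the 5-OH is locked in a hydrogen bond to C4=O) binds to sulfur (interrupted Pummerer reaction), and the aryloxysulfonium ion undergoes a charge-accelerated [3,3]-sigmatropic rearrangement (sulfonium analogue of the aromatic Claisen rearrangement) that joins C5', the only free position ortho to sulfur, to flavone C8, the ortho position favoured in Claisen shifts from O7 of 5-hydroxyflavones, after which both rings rearomatise and the remote C2 is untouched.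

**Step 5**
Reactants: 9 (2S)-5'-(acacetin-8-yl)-6'-(methylsulfanyl)homoeriodictyol 4',5,7-triacetate
Product: 10 (2S)-5'-(acacetin-8-yl)homoeriodictyol 4',5,7-triacetate
Conditions: Raney Ni (W-2, washed neutral, aged in acetone), acetone–THF, rt
Reagents that add atoms: none
Why: Reductive desulfurisation with acetone-deactivated Raney Ni cleaves the aryl C–S bond and leaves H at C6', while the aryl ketone, the 4-pyranone C=C and the acetates are not reduced under these hydrogen-poor conditions.

**Step 6**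
Reactants: 10 (2S)-5'-(acacetin-8-yl)homoeriodictyol 4',5,7-triacetate
Product: 11 target, (2S)-2-[3-(5,7-dihydroxy-2-(4-hydroxyphenyl)-4-oxo-4H-chromen-8-yl)-4,5-dihydroxyphenyl]-5,7-dihydroxychroman-4-one
Conditions: BBr3 (12 equiv), CH2Cl2, −78 → 0 °C; then MeOH, 40 °C
Reagents that add atoms: none
Why: BBr3 cleaves both aryl methyl ethers (Lewis acid–base complex, then SN2 by bromide at methyl) and the HBr/MeOH formed on quenching transesterifies the three aryl acetates, ring C being spared because O1 is a poorly basic vinylogous-ester oxygen and C2–H is not acidic, so the S configuration is kept.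

**Compound list**
1 | (2S)-homoeriodictyol, (2S)-5,7-dihydroxy-2-(4-hydroxy-3-methoxyphenyl)chroman-4-one | O=C1C[C@@H](c2ccc(O)c(OC)c2)Oc2cc(O)cc(O)c21 | starting material
2 | acacetin, 5,7-dihydroxy-2-(4-methoxyphenyl)-4H-chromen-4-one | COc1ccc(cc1)-c1cc(=O)c2c(O)cc(O)cc2o1 | starting material
3 | (2S)-homoeriodictyol 4',5,7-triacetate, (2S)-2-(4-acetoxy-3-methoxyphenyl)-4-oxochroman-5,7-diyl diacetate | O=C1C[C@@H](c2ccc(OC(C)=O)c(OC)c2)Oc2cc(OC(C)=O)cc(OC(C)=O)c21 | intermediate
4 | [5-acetoxy-2-((2S)-5,7-diacetoxy-4-oxochroman-2-yl)-4-methoxyphenyl]dimethylsulfonium triflate (S at C6'; formed in the flask) | O=C1C[C@@H](c2cc(OC)c(OC(C)=O)cc2[S+](C)C)Oc2cc(OC(C)=O)cc(OC(C)=O)c21.[O-]S(=O)(=O)C(F)(F)F | intermediate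
5 | (2S)-6'-(methylsulfanyl)homoeriodictyol 4',5,7-triacetate, (2S)-2-[4-acetoxy-5-methoxy-2-(methylsulfanyl)phenyl]-4-oxochroman-5,7-diyl diacetate | O=C1C[C@@H](c2cc(OC)c(OC(C)=O)cc2SC)Oc2cc(OC(C)=O)cc(OC(C)=O)c21 | intermediate
6 | (2S)-6'-(methylsulfinyl)homoeriodictyol 4',5,7-triacetate, both epimers at sulfur | O=C1C[C@@H](c2cc(OC)c(OC(C)=O)cc2S(C)=O)Oc2cc(OC(C)=O)cc(OC(C)=O)c21 | intermediate
7 | methyl(aryl)(trifluoroacetoxy)sulfonium trifluoroacetate derived from 6 (aryl = ring B at C6'; formed in the flask) | O=C1C[C@@H](c2cc(OC)c(OC(C)=O)cc2[S+](C)OC(=O)C(F)(F)F)Oc2cc(OC(C)=O)cc(OC(C)=O)c21.[O-]C(=O)C(F)(F)F | intermediate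
8 | methyl(aryl)(acacetin-7-yloxy)sulfonium trifluoroacetate (S bridges C6' and flavone O7; formed in the flask) | O=C1C[C@@H](c2cc(OC)c(OC(C)=O)cc2[S+](C)Oc2cc(O)c3c(=O)cc(-c4ccc(OC)cc4)oc3c2)Oc2cc(OC(C)=O)cc(OC(C)=O)c21.[O-]C(=O)C(F)(F)F | intermediate
9 | (2S)-2-[4-acetoxy-3-(5,7-dihydroxy-2-(4-methoxyphenyl)-4-oxo-4H-chromen-8-yl)-5-methoxy-2-(methylsulfanyl)phenyl]-4-oxochroman-5,7-diyl diacetate (hindered biaryl, possibly a mixture of rotamers) | O=C1C[C@@H](c2cc(OC)c(OC(C)=O)c(-c3c(O)cc(O)c4c(=O)cc(-c5ccc(OC)cc5)oc34)c2SC)Oc2cc(OC(C)=O)cc(OC(C)=O)c21 | intermediate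
10 | (2S)-2-[4-acetoxy-3-(5,7-dihydroxy-2-(4-methoxyphenyl)-4-oxo-4H-chromen-8-yl)-5-methoxyphenyl]-4-oxochroman-5,7-diyl diacetate | O=C1C[C@@H](c2cc(OC)c(OC(C)=O)c(-c3c(O)cc(O)c4c(=O)cc(-c5ccc(OC)cc5)oc34)c2)Oc2cc(OC(C)=O)cc(OC(C)=O)c21 | intermediate
11 | (2S)-2-[3-(5,7-dihydroxy-2-(4-hydroxyphenyl)-4-oxo-4H-chromen-8-yl)-4,5-dihydroxyphenyl]-5,7-dihydroxychroman-4-one | O=C1C[C@@H](c2cc(O)c(O)c(-c3c(O)cc(O)c4c(=O)cc(-c5ccc(O)cc5)oc34)c2)Oc2cc(O)cc(O)c21 | target

**Step count**
Total: 6 steps. Longest linear sequence: 6 steps (1 → 3 → 5 → 6 → 9 → 10 → 11); 2 is used as bought.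

**Steps most likely to fail**

Step 4 (tethered coupling). The ring B sulfonium has to capture a weakly nucleophilic, poorly soluble 7-OH and then close a biaryl that is tetra-ortho-substituted at this stage. The expected leaks are Pummerer loss through S–CH3, direct C–S bond formation at C6/C8 of 2, and migration to flavone C6 instead of C8. The fallback sets out from 3 and returns at 10 (step 5 is then not needed); it replaces sulfur by trivalent iodine as the tether. 3 is iodinated para to the 3'-methoxy group (NIS, cat. TFA, MeCN, rt) to the 6'-iodo triacetate F1, and F1 is oxidised (NaBO3·4H2O, AcOH, 45 °C) to the 6'-(diacetoxyiodo) triacetate F2. Exchange of one acetate on iodine for the 7-OH of 2 needs no nucleophilic oxygen and offers no α-C–H for a Pummerer leak; it is followed by the iodonium [3,3] shift (TMSOTf, CH2Cl2–MeCN, −40 °C → rt) to give the 6'-iodo biaryl F3. Hydrogenolysis (H2, Pd/C, NaOAc, EtOAc, rt) removes iodine and gives 10.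

Step 6 (global deprotection). The excess BBr3 at 0 °C is needed mainly for the unactivated ring F anisole; it may open ring C (chalcone, loss of ee) or leave partial ethers. The fallback sets out from 2, uses 6 unchanged and returns at 11; it removes the hard methyl ether before the chiral half is attached. 2 is demethylated in a pyridinium chloride melt (190 °C) to apigenin F4, peracetylated (Ac2O, pyridine) to apigenin 4',5,7-triacetate F5, and selectively 7-O-deacetylated (PhSH, imidazole, NMP, 0 °C) to 4',5-di-O-acetylapigenin F6. F6 is coupled with 6 as in step 4 to the biaryl sulfide pentaacetate F7 and desulfurised as in step 5 to the biaryl pentaacetate F8. Only the ortho-oxygenated ring B methyl ether then remains; BCl3/nBu4NI (CH2Cl2, −78 → 0 °C), then MeOH at 40 °C, gives 11 without BBr3.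

Step 2 (C–H methylthiolation). Activated DMSO is a strong electrophile and liberates TfOH, so attack on ring A, acetate loss, or acid- or amine-promoted opening of ring C are possible. The fallback sets out from 3 and returns at 5; it makes the C–S bond by cross-coupling instead of C–H substitution. 3 is brominated (NBS, MeCN, rt; same para-to-OMe preference) to the 6'-bromo triacetate F9. Nickel-catalysed reductive thiolation (NiBr2(bpy) cat., Zn, MeSSMe, DMF, 80 °C; zerovalent nickel inserts into the C–Br bond) then gives 5 under neutral conditions.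

**Further compounds**
F1 | step 4 | (2S)-6'-iodohomoeriodictyol 4',5,7-triacetate | O=C1C[C@@H](c2cc(OC)c(OC(C)=O)cc2I)Oc2cc(OC(C)=O)cc(OC(C)=O)c21
F2 | step 4 | (2S)-6'-(diacetoxyiodo)homoeriodictyol 4',5,7-triacetate | O=C1C[C@@H](c2cc(OC)c(OC(C)=O)cc2I(OC(C)=O)OC(C)=O)Oc2cc(OC(C)=O)cc(OC(C)=O)c21
F3 | step 4 | (2S)-5'-(acacetin-8-yl)-6'-iodohomoeriodictyol 4',5,7-triacetate | O=C1C[C@@H](c2cc(OC)c(OC(C)=O)c(-c3c(O)cc(O)c4c(=O)cc(-c5ccc(OC)cc5)oc34)c2I)Oc2cc(OC(C)=O)cc(OC(C)=O)c21
F4 | step 6 | apigenin, 5,7-dihydroxy-2-(4-hydroxyphenyl)-4H-chromen-4-one | Oc1ccc(cc1)-c1cc(=O)c2c(O)cc(O)cc2o1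
F5 | step 6 | apigenin 4',5,7-triacetate | CC(=O)Oc1ccc(cc1)-c1cc(=O)c2c(OC(C)=O)cc(OC(C)=O)cc2o1
F6 | step 6 | 4',5-di-O-acetylapigenin (7-OH free) | CC(=O)Oc1ccc(cc1)-c1cc(=O)c2c(OC(C)=O)cc(O)cc2o1
F7 | step 6 | (2S)-5'-(4',5-di-O-acetylapigenin-8-yl)-6'-(methylsulfanyl)homoeriodictyol 4',5,7-triacetate | O=C1C[C@@H](c2cc(OC)c(OC(C)=O)c(-c3c(O)cc(OC(C)=O)c4c(=O)cc(-c5ccc(OC(C)=O)cc5)oc34)c2SC)Oc2cc(OC(C)=O)cc(OC(C)=O)c21
F8 | step 6 | (2S)-5'-(4',5-di-O-acetylapigenin-8-yl)homoeriodictyol 4',5,7-triacetate | O=C1C[C@@H](c2cc(OC)c(OC(C)=O)c(-c3c(O)cc(OC(C)=O)c4c(=O)cc(-c5ccc(OC(C)=O)cc5)oc34)c2)Oc2cc(OC(C)=O)cc(OC(C)=O)c21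
F9 | step 2 | (2S)-6'-bromohomoeriodictyol 4',5,7-triacetate | O=C1C[C@@H](c2cc(OC)c(OC(C)=O)cc2Br)Oc2cc(OC(C)=O)cc(OC(C)=O)c21
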